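The four C–CH3 bonds at C3 of the two terminal rings A and E are cut (every ring is numbered with butyryl on C1 and oxygen on C2, C4 and C6). These quaternary carbons, flanked by the enolic carbons C2 and C4, are the only sp3 ring atoms. Without their methyl groups all five rings are the same 2,4,6-trihydroxybutyrophenone unit. The precursor is the unprotected, all-aromatic, CH2-bridged pentamer 14, whose only two ring C–H positions are C3 of rings A and E. One operation with iodomethane and methoxide methylates each twice, dearomatises both end rings and delivers the target. Pentamer 14 comes convergently from a central bis-Mannich base and two dimers.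

Key step: step 5

Remark: the target has no stereocentre and is achiral, so no enantiomer has to be selected; it is drawn as one of its enol tautomers, and paraformaldehyde, a polymer, is entered with the SMILES of the CH2O unit it delivers.

Step 1
Reactants: 1 phloroglucinol; 2 butyryl chloride
Product: 3 butyrylphloroglucinol [1-(2,4,6-trihydroxyphenyl)butan-1-one]
Conditions: AlCl3 (3.5 equiv), CH2Cl2–PhNO2, 0 → 40 °C; ice/aq. HCl
Reagents that add atoms: butyryl chloride, CCCC(Cl)=O
Why: Friedel–Crafts acylation of a very electron-rich arene, in which the first, aluminium-chelated acyl group deactivates the ring, so monoacylation should prevail.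

Step 2
Reactants: 3 butyrylphloroglucinol (two molecules per bridge, used in threefold excess over CH2O); 4 paraformaldehyde
Product: 7 dimer bis(3-butanoyl-2,4,6-trihydroxyphenyl)methane, via hydroxymethyl monomer 5 (not isolated), via monomer o-quinone methide 6 (not isolated)
Conditions: (CH2O)n (0.33 equiv CH2O per 3), NaOAc, AcOH, 70 °C; excess 3 washed out with warm water and recycled
Reagents that add atoms: formaldehyde (from paraformaldehyde 4), C=O
Why: Lederer–Manasse hydroxymethylation gives 5, loss of water gives 6, and a second molecule of 3 adds through a free ring carbon (conjugate Friedel–Crafts alkylation), while the excess of 3 should stop chain growth at the dimer.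

Step 3
Reactants: 3 butyrylphloroglucinol; 4 paraformaldehyde; 8 dimethylamine
Product: 10 bis-Mannich base 1-{3,5-bis[(dimethylamino)methyl]-2,4,6-trihydroxyphenyl}butan-1-one, via mono-Mannich base 9 (not isolated)
Conditions: (CH2O)n (2.5 equiv) and Me2NH (2.5 equiv, 33% in EtOH) premixed, EtOH, 40 °C; then 3 added slowly, 0 °C → rt; precipitate filtered cold and used at once
Reagents that add atoms: formaldehyde (from paraformaldehyde 4), C=O; dimethylamine, CNC
Why: Twofold phenolic Mannich reaction at the two equivalent free ring carbons C3 and C5, where inverse addition into excess preformed aminomethylating agent should make the second aminomethylation of 9 faster than its self-condensation, and the zwitterionic bis-base should leave the solution.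

Step 4
Reactants: 10 bis-Mannich base; 7 dimer (two molecules incorporated, 8 equiv used)
Product: 14 all-aromatic linear pentamer (five butyrylphloroglucinol rings A–E joined by four CH2 bridges; rings B–D bridged at C3 and C5; rings A and E bridged at C5 with H at C3), via first o-quinone methide 11 (not isolated), via half-coupled Mannich base 12 (not isolated), via second o-quinone methide 13 (not isolated)
Conditions: 10 added slowly to 7 (8 equiv), NaOAc, AcOH–1,4-dioxane, 70 °C, N2; Sephadex LH-20, excess 7 recycled
Reagents that add atoms: none
Why: Deaminative o-quinone methide generation from a phenolic Mannich base followed by conjugate Friedel–Crafts addition of the free ring carbon of 7, run twice, with slow addition and a large excess of 7 to favour capping over chain growth and a weakly acidic buffer to avoid base-induced bridge exchange.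

Step 5
Reactants: 14 all-aromatic pentamer; 15 iodomethane
Product: 17 target CNP0188003.0 (chain as in 14 but rings A and E are 3,3-dimethyl dienone rings), via bis(C-methyl) aromatic pentamer 16 (not isolated)
Conditions: NaOMe (10 equiv), MeI (4.4 equiv, in portions), degassed MeOH, 0 °C → rt, N2; cold 1 M HCl; crystallisation from aqueous MeOH
Reagents that add atoms: iodomethane, CI
Why: Methoxide turns all rings into phenoxides, and the ambident anions of rings A and E attack iodomethane (SN2) through C3, the only ring carbon still bearing hydrogen, which after proton loss gives the still aromatic 16; a second SN2 attack from the same, now methyl-bearing C3 builds the quaternary carbon and leaves each end ring as a β-triketone enolate that can no longer rearomatise. The closest known reaction type is the alkylative dearomatisation (C,C-dimethylation) of acylphloroglucinols with MeI/NaOMe to acylfilicinic acids, run here at two remote ends of one molecule that do not influence each other. No ring is closed and no stereocentre arises, because each new quaternary carbon carries two identical methyl groups. C- over O-methylation is required, and it should follow from the soft electrophile, the hydrogen-bonding solvent that shields the oxygens, and the chelation of the C2/C6 oxygens to the butyryl carbonyl. Attack on rings A/E rather than B–D is required, and the substrate provides it: every ring carbon of B–D and C5 of A/E carries a bulky arylmethyl group held in an inter-ring hydrogen-bond network, whereas C3 of A/E carries only H and then CH3. Over-methylation is limited by the near-stoichiometric charge of MeI and by the low nucleophilicity of the strongly acidic triketone enolate, and low temperature with a prompt acidic quench should limit retro-Michael exchange of the bridges.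

Compound list
1 | phloroglucinol | Oc1cc(O)cc(O)c1 | starting material
2 | butyryl chloride | CCCC(Cl)=O | starting material
3 | butyrylphloroglucinol, 1-(2,4,6-trihydroxyphenyl)butan-1-one | CCCC(=O)c1c(O)cc(O)cc1O | intermediate
4 | paraformaldehyde (SMILES of the CH2O unit delivered) | C=O | starting material
5 | 1-[2,4,6-trihydroxy-3-(hydroxymethyl)phenyl]butan-1-one (not isolated) | CCCC(=O)c1c(O)cc(O)c(CO)c1O | intermediate
6 | o-quinone methide of the monomer, 2-butanoyl-3,5-dihydroxy-6-methylidenecyclohexa-2,4-dien-1-one (not isolated) | CCCC(=O)C1=C(O)C=C(O)C(=C)C1=O | intermediate
7 | dimer, bis(3-butanoyl-2,4,6-trihydroxyphenyl)methane | CCCC(=O)c1c(O)cc(O)c(Cc2c(O)cc(O)c(C(=O)CCC)c2O)c1O | intermediate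
8 | dimethylamine | CNC | starting material
9 | mono-Mannich base, 1-{3-[(dimethylamino)methyl]-2,4,6-trihydroxyphenyl}butan-1-one (not isolated) | CCCC(=O)c1c(O)cc(O)c(CN(C)C)c1O | intermediate
10 | bis-Mannich base, 1-{3,5-bis[(dimethylamino)methyl]-2,4,6-trihydroxyphenyl}butan-1-one | CCCC(=O)c1c(O)c(CN(C)C)c(O)c(CN(C)C)c1O | intermediate
11 | first o-quinone methide, 10 minus one dimethylamine (not isolated) | CCCC(=O)C1=C(O)C(CN(C)C)=C(O)C(=C)C1=O | intermediate
12 | half-coupled Mannich base, central ring bearing one dimer unit and one CH2NMe2 arm (not isolated) | CCCC(=O)c1c(O)c(CN(C)C)c(O)c(Cc2c(O)c(Cc3c(O)cc(O)c(C(=O)CCC)c3O)c(O)c(C(=O)CCC)c2O)c1O | intermediate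
13 | second o-quinone methide, 12 minus dimethylamine (not isolated) | CCCC(=O)C1=C(O)C(Cc2c(O)c(Cc3c(O)cc(O)c(C(=O)CCC)c3O)c(O)c(C(=O)CCC)c2O)=C(O)C(=C)C1=O | intermediate
14 | all-aromatic linear methylene-bridged pentamer of butyrylphloroglucinol | CCCC(=O)c1c(O)cc(O)c(Cc2c(O)c(Cc3c(O)c(Cc4c(O)c(Cc5c(O)cc(O)c(C(=O)CCC)c5O)c(O)c(C(=O)CCC)c4O)c(O)c(C(=O)CCC)c3O)c(O)c(C(=O)CCC)c2O)c1O | intermediate
15 | iodomethane | CI | starting material
16 | pentamer with one C-methyl group at C3 of each end ring, all rings aromatic (not isolated) | CCCC(=O)c1c(O)c(C)c(O)c(Cc2c(O)c(Cc3c(O)c(Cc4c(O)c(Cc5c(O)c(C)c(O)c(C(=O)CCC)c5O)c(O)c(C(=O)CCC)c4O)c(O)c(C(=O)CCC)c3O)c(O)c(C(=O)CCC)c2O)c1O | intermediate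
17 | CNP0188003.0, pentamer with two terminal butyrylfilicinic acid rings (achiral) | CCCC(=O)C1=C(O)C(C)(C)C(O)=C(Cc2c(O)c(Cc3c(O)c(Cc4c(O)c(CC5=C(O)C(C)(C)C(O)=C(C(=O)CCC)C5=O)c(O)c(C(=O)CCC)c4O)c(O)c(C(=O)CCC)c3O)c(O)c(C(=O)CCC)c2O)C1=O | target

Total step count: 5
Longest linear sequence: 4 (step 1 → step 2 or step 3 → step 4 → step 5)

Steps most likely to fail

**Step 5.** Several processes could spoil this step:
- Methylation may stray to oxygen or to bridge-bearing ring carbons.
- The fourfold conversion may stop short and spread the material over partly methylated species.
- The basic medium may cleave and re-form the methylene bridges by retro-Michael/re-addition, which changes the chain length.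

The fallback dearomatises at the monomer stage, where the reaction is established and its product can be purified. It sets out from 3.
- MeI/NaOMe in MeOH should give butyrylfilicinic acid F1.
- Aminomethylation of its single free ring carbon with paraformaldehyde and dimethylamine should give the C5 Mannich base F2.
- Heating F2 with excess 3 in NaOAc/AcOH should give the mixed filicinic acid–phloroglucinol dimer F3.
- F3 has only one free aromatic carbon, so it cannot extend a chain. A slight excess over two equivalents of F3 is coupled with bis-Mannich base 10 under the conditions of step 4. The fallback comes back to the route at 17.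

**Step 4.** The chain may grow beyond five rings, because the product keeps two nucleophilic ends like the dimer. The second arm may couple incompletely, and removal of the large excess of dimer may be laborious.

The fallback grows the chain from the centre with the cheap monomer as the only nucleophile. The monomer can be used in much larger excess and washed out with warm water. It sets out from 10.
- Coupling with a large excess of 3 (NaOAc, AcOH–dioxane, 70 °C) should give the trimer F4.
- Twofold Mannich reaction at its two free end carbons should give the trimer bis-Mannich base F5.
- A second coupling with a large excess of 3 comes back to the route at 14.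

**Step 3.** The mono-aminomethylated intermediate may lose amine prematurely and self-condense to oligomers, or the bis-base may decompose during isolation.

The fallback replaces the amine by a sulfinate leaving group and triggers the coupling with mild base instead of heat. It sets out from 3.
- Three-component sulfonylmethylation with paraformaldehyde and sodium p-toluenesulfinate in aqueous formic acid should give the crystalline, storable bis-sulfone F6.
- With excess 7 and NaHCO3 in aqueous THF at room temperature, F6 should expel sulfinate arm by arm and be capped by the dimer. The fallback comes back to the route at 14.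

Further compounds
F1 | step 5 | butyrylfilicinic acid, 2-butanoyl-3,5-dihydroxy-4,4-dimethylcyclohexa-2,5-dien-1-one | CCCC(=O)C1=C(O)C(C)(C)C(O)=CC1=O
F2 | step 5 | Mannich base of butyrylfilicinic acid, (dimethylamino)methyl group on the former free ring carbon | CCCC(=O)C1=C(O)C(C)(C)C(O)=C(CN(C)C)C1=O
F3 | step 5 | mixed dimer, butyrylfilicinic acid–CH2–butyrylphloroglucinol | CCCC(=O)C1=C(O)C(C)(C)C(O)=C(Cc2c(O)cc(O)c(C(=O)CCC)c2O)C1=O
F4 | step 4 | linear methylene-bridged trimer of butyrylphloroglucinol | CCCC(=O)c1c(O)cc(O)c(Cc2c(O)c(Cc3c(O)cc(O)c(C(=O)CCC)c3O)c(O)c(C(=O)CCC)c2O)c1O
F5 | step 4 | trimer bis-Mannich base, one CH2NMe2 group on the free carbon of each end ring | CCCC(=O)c1c(O)c(CN(C)C)c(O)c(Cc2c(O)c(Cc3c(O)c(CN(C)C)c(O)c(C(=O)CCC)c3O)c(O)c(C(=O)CCC)c2O)c1O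
F6 | step 3 | bis-sulfone, 1-{2,4,6-trihydroxy-3,5-bis[(4-methylphenyl)sulfonylmethyl]phenyl}butan-1-one | CCCC(=O)c1c(O)c(CS(=O)(=O)c2ccc(C)cc2)c(O)c(CS(=O)(=O)c2ccc(C)cc2)c1O
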